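**Retrosynthetic overview**
1. Numbering (azulene): cyclopentane C1–C2–C3–C3a–C8a, cycloheptene C3a–C4–C5–C6–C7–C8–C8a. Target 29 ⇐ 4-O-aroylation, C6=C7 enal by β-elimination at C7, C4–OH by hydroxyl-directed reduction of a C4 ketone.
2. Enabling feature: the oxygen-bearing C4 lies between ring-fusion carbon C3a and the C5–C6=C7 unit, so C3a–C4(O)–C5–C6–C7 is the carbon backbone of a 3-oxidopyrylium (oxido on C4, ring oxygen spanning C3a and C7). The two remaining ring atoms C8–C8a are a CH2=C(CH3) alkene tied to C3a by the C3–C2–C1 chain of the cyclopentane.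
3. Key disconnection: C7–C8 and C3a–C8a by an intramolecular oxidopyrylium–alkene [5+2] cycloaddition that closes the cyclopentane and the seven-membered ring together and sets C8a and C3a (as C–O) from the one stored stereocentre C3. The C3a–O–C7 bridge is temporary: cut at C3a with SmI2, expelled from C7 when the enal forms.
4. The ylide comes from an Achmatowicz pyranone of furyl diol 10, in which only the tertiary carbinol C3 (Sharpless epoxidation) is controlled; the epimeric furyl carbinol and both anomers converge on one planar ylide.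
5. Ring order: furan → pyranone → cyclopentane + cycloheptane (one step) → removal of the oxygen bridge.

Key step: step 8

Notation: for the bicyclic compounds the azulene numbering of the target is used; β is the face of the C8a methyl group, α the opposite face (that of H-3a in the target).

Step 1
Reactants: 1 prop-2-yn-1-ol; 2 isopropylmagnesium chloride
Product: 3 3-methyl-2-methylidenebutan-1-ol
Conditions: 2 (2.5 equiv), CuI (10 mol %), Et2O/THF, −10 °C to rt; aq. NH4Cl
Reagents that add atoms: none
Why: Copper-catalysed anti-carbomagnesiation of the propargylic magnesium alkoxide puts the isopropyl group on the internal alkyne carbon, and protonolysis gives the 2-substituted allylic alcohol; no stereocentre is formed.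

Step 2
Reactants: 3 3-methyl-2-methylidenebutan-1-ol
Product: 4 [(2R)-2-(propan-2-yl)oxiran-2-yl]methanol
Conditions: Ti(OiPr)4 (10 mol %), D-(−)-diethyl tartrate (12 mol %), t-BuOOH (2 equiv), 4 Å molecular sieves, CH2Cl2, −20 °C
Reagents that add atoms: tert-butyl hydroperoxide CC(C)(C)OO
Why: Sharpless asymmetric epoxidation of a 2-substituted allylic alcohol, in which the D-(−)-tartrate ligand should direct oxygen to the alkene face that gives the (R)-epoxide; this centre becomes C3 of the target and is the only one set by a reagent.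

Step 3
Reactants: 4 [(2R)-2-(propan-2-yl)oxiran-2-yl]methanol; 5 (2-methylprop-2-en-1-yl)magnesium chloride
Product: 6 (2R)-5-methyl-2-(propan-2-yl)hex-5-ene-1,2-diol
Conditions: 5 (3 equiv), CuI (10 mol %), THF, −30 to 0 °C; aq. NH4Cl
Reagents that add atoms: none
Why: Copper-catalysed SN2 opening of the 2,2-disubstituted epoxide by the allylic Grignard reagent should occur at the unsubstituted CH2 terminus, so the quaternary carbinol centre is untouched and the tether alkene is installed.

Step 4
Reactants: 6 (2R)-5-methyl-2-(propan-2-yl)hex-5-ene-1,2-diol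
Product: 7 (2R)-2-hydroxy-5-methyl-2-(propan-2-yl)hex-5-enal
Conditions: IBX (1.5 equiv), DMSO, rt; used crude
Reagents that add atoms: none
Why: IBX oxidation takes the primary alcohol of a 1,2-diol to the aldehyde without glycol cleavage and leaves the tertiary alcohol and its stereocentre alone.

Step 5
Reactants: 7 (2R)-2-hydroxy-5-methyl-2-(propan-2-yl)hex-5-enal; 8 furan
Product: 10 (2R)-1-(furan-2-yl)-5-methyl-2-(propan-2-yl)hex-5-ene-1,2-diol (both C1 epimers), via 2-furyllithium 9 (not isolated)
Conditions: 8 (4 equiv), n-BuLi (3.5 equiv), THF, 0 °C; then 7, −78 to 0 °C; H2O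
Reagents that add atoms: none
Why: 1,2-Addition of 2-lithiofuran (α-lithiation of furan) to the aldehyde, one equivalent being spent on the tertiary hydroxyl; the new carbinol centre forms as a mixture, which is harmless because this carbon becomes planar in step 8.

Step 6
Reactants: 10 (2R)-1-(furan-2-yl)-5-methyl-2-(propan-2-yl)hex-5-ene-1,2-diol
Product: 12 6-hydroxy-2-[(3R)-3-hydroxy-2,6-dimethylhept-6-en-3-yl]-2H-pyran-3(6H)-one (epimers at C2 and C6), via furan endoperoxide 11 (not isolated)
Conditions: O2, tetraphenylporphyrin (cat.), visible light, CH2Cl2, −78 °C; then Me2S (3 equiv), −78 °C to rt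
Reagents that add atoms: dioxygen O=O
Why: Achmatowicz rearrangement in its singlet-oxygen form: [4+2] addition of singlet oxygen to the furan (far faster than an ene reaction at the 1,1-disubstituted alkene) and reduction of the endoperoxide by Me2S give the cis-enedione, which closes through the secondary carbinol oxygen to the pyranone hemiacetal; its two ring stereocentres are mixtures by design.

Step 7
Reactants: 12 6-hydroxy-2-[(3R)-3-hydroxy-2,6-dimethylhept-6-en-3-yl]-2H-pyran-3(6H)-one
Product: 14 6-acetoxy-2-[(3R)-2,6-dimethyl-3-(trimethylsilyloxy)hept-6-en-3-yl]-2H-pyran-3(6H)-one, via acetoxypyranone 13 (not isolated)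
Conditions: Ac2O (1.5 equiv), pyridine, DMAP (cat.), CH2Cl2, 0 °C; then N-(trimethylsilyl)imidazole (3 equiv), rt
Reagents that add atoms: acetic anhydride CC(=O)OC(C)=O; N-(trimethylsilyl)imidazole C[Si](C)(C)n1ccnc1
Why: Selective acetylation of the lactol hydroxyl gives the leaving group for ylide formation, and silylation then masks the tertiary hydroxyl, which would otherwise add to the anomeric carbon and trap the material as a bicyclic ketal once the ylide is reprotonated.

Step 8
Reactants: 14 6-acetoxy-2-[(3R)-2,6-dimethyl-3-(trimethylsilyloxy)hept-6-en-3-yl]-2H-pyran-3(6H)-one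
Product: 17 3aα,7α-epoxy-3β-hydroxy-8aβ-methyl-3α-(propan-2-yl)-2,3,3a,7,8,8a-hexahydroazulen-4(1H)-one, via oxidopyrylium ylide 15 (not isolated), via O-silyl cycloadduct 16 (not isolated)
Conditions: Et3N (3 equiv), MeCN (0.01 M), 60 °C; then citric acid, MeOH, 0 °C
Reagents that add atoms: none
Why: Et3N removes H-2 of 14 and acetate leaves from C6 (E1cB), so every C2 epimer and anomer of 14 gives the same planar 3-oxidopyrylium ylide 15, whose termini (future C3a and C7) add suprafacially across the tethered CH2=C(CH3) unit in a concerted, asynchronous thermal [5+2] (4π + 2π) cycloaddition; mild acid then removes the silyl group. The closest known reaction type is the intramolecular oxidopyrylium–alkene [5+2] cycloaddition of 2-(pent-4-enyl) ylides made from Achmatowicz acetoxypyranones. The cyclopentane closes by C3a–C8a bonding across the three-carbon tether (the only regiochemistry the tether length allows), and the seven-membered carbocycle closes in the same event by C7–C8 bonding, as an 8-oxabicyclo[3.2.1]oct-3-en-2-one. C8a is set because the short tether can only span the exo side of the forming bicycle, which leaves the methyl group endo and therefore anti to the C3a–O bond (the trans ring-fusion relationship once that oxygen is replaced by hydrogen), while C3a and C7 are held cis by the oxygen bridge. C3 relays its configuration by allylic strain: the isopropyl group cannot sit on the flank of the ylide carbon that carries the C4 oxido group, so the silyloxy group lies in the ylide plane beside it, the tether rises on the ring-oxygen side and the isopropyl group points away from the alkene, which should give O3 syn to C4 and isopropyl syn to the bridge as in the target. The step needs this π-facial selectivity and a cycloaddition faster than ylide dimerisation or hydroxyl trapping; the substitution at C3, the O-silyl mask, high dilution and the electron-rich 1,1-disubstituted alkene are meant to secure them.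

Step 9
Reactants: 17 3aα,7α-epoxy-3β-hydroxy-8aβ-methyl-3α-(propan-2-yl)-2,3,3a,7,8,8a-hexahydroazulen-4(1H)-one; 18 1,3-dioxolane
Product: 19 6α-(1,3-dioxolan-2-yl)-3aα,7α-epoxy-3β-hydroxy-8aβ-methyl-3α-(propan-2-yl)octahydroazulen-4(1H)-one
Conditions: benzophenone (0.3 equiv), 18 as solvent, hν (350 nm), rt
Reagents that add atoms: none
Why: Giese-type radical conjugate addition under photochemical hydrogen-atom transfer: triplet benzophenone abstracts H-2 of the dioxolane, the nucleophilic dioxolan-2-yl radical adds to the enone β-carbon C6 from the exo face (that of the oxygen bridge) and the α-keto radical takes hydrogen from the solvent, which installs the masked formyl carbon; the C6 centre is destroyed later.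

Step 10
Reactants: 19 6α-(1,3-dioxolan-2-yl)-3aα,7α-epoxy-3β-hydroxy-8aβ-methyl-3α-(propan-2-yl)octahydroazulen-4(1H)-one
Product: 22 6α-(1,3-dioxolan-2-yl)-3β,7α-dihydroxy-8aβ-methyl-3α-(propan-2-yl)-3aα-H-octahydroazulen-4(1H)-one (trans-fused), via bis(diiodosamarium) enolate 20 (not isolated), via cis-fused 3a-epimer 21 (not isolated)
Conditions: SmI2 (2.5 equiv), MeOH (5 equiv), THF, −78 °C; aq. NH4Cl; then imidazole (3 equiv), CH2Cl2, 35 °C
Reagents that add atoms: none
Why: SmI2 reduction of an α-alkoxy ketone: the ketyl expels the C3a–O bond to give enolate 20 and the C7 alkoxide, protonation creates H-3a, and imidazole-mediated enolisation (epimerisation of a β-hydroxy ketone without retro-aldol) should funnel any cis-fused epimer 21 into 22, expected to be the more stable because only there can O3–H hydrogen-bond to the C4 carbonyl while C4 stays off the isopropyl face.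

Step 11
Reactants: 22 6α-(1,3-dioxolan-2-yl)-3β,7α-dihydroxy-8aβ-methyl-3α-(propan-2-yl)-3aα-H-octahydroazulen-4(1H)-one
Product: 23 7α-acetoxy-6α-(1,3-dioxolan-2-yl)-3β-hydroxy-8aβ-methyl-3α-(propan-2-yl)-3aα-H-octahydroazulen-4(1H)-one
Conditions: Ac2O (1.5 equiv), pyridine, DMAP (cat.), CH2Cl2, 0 °C
Reagents that add atoms: acetic anhydride CC(=O)OC(C)=O
Why: Acetylation of the only secondary hydroxyl (C7) distinguishes it from the C4 hydroxyl made next and turns it into the leaving group for step 14; the tertiary alcohol should not react.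

Step 12
Reactants: 23 7α-acetoxy-6α-(1,3-dioxolan-2-yl)-3β-hydroxy-8aβ-methyl-3α-(propan-2-yl)-3aα-H-octahydroazulen-4(1H)-one
Product: 24 7α-acetoxy-6α-(1,3-dioxolan-2-yl)-8aβ-methyl-3α-(propan-2-yl)-3aα-H-decahydroazulene-3β,4α-diol
Conditions: Me4NBH(OAc)3 (5 equiv), MeCN/AcOH (2:1), −30 to 0 °C
Reagents that add atoms: none
Why: Hydroxyl-directed Evans–Saksena-type reduction: the C3 hydroxyl exchanges onto boron and delivers hydride intramolecularly to the carbonyl face on its own side, which should place the new C4 hydroxyl on the α face, cis to H-3a as in the target.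

Step 13
Reactants: 24 7α-acetoxy-6α-(1,3-dioxolan-2-yl)-8aβ-methyl-3α-(propan-2-yl)-3aα-H-decahydroazulene-3β,4α-diol; 25 4-[(tert-butyldimethylsilyl)oxy]benzoic acid
Product: 26 4α-O-[4-(tert-butyldimethylsilyloxy)benzoyl] ester of 24
Conditions: 25 (1.5 equiv), DCC (1.5 equiv), DMAP (0.5 equiv), CH2Cl2, rt
Reagents that add atoms: none
Why: Steglich esterification of the only secondary alcohol; the hindered tertiary C3 hydroxyl should not acylate and no stereocentre is touched.

Step 14
Reactants: 26 4α-O-[4-(tert-butyldimethylsilyloxy)benzoyl] ester of 24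
Product: 28 O-(tert-butyldimethylsilyl) ether of the target, via β-acetoxy aldehyde 27 (not isolated)
Conditions: 1 M HCl, THF, rt; then DBU (2 equiv), CH2Cl2, 0 °C
Reagents that add atoms: water O
Why: Acid hydrolysis of the dioxolane gives β-acetoxy aldehyde 27, and DBU then effects E1cB loss of acetate across C6–C7, the only position β to the formyl group that carries a leaving group, which gives the conjugated enal and removes the last trace of the oxygen bridge.

Step 15
Reactants: 28 O-(tert-butyldimethylsilyl) ether of the target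
Product: 29 [(3R,3aS,4S,8aR)-6-formyl-3-hydroxy-8a-methyl-3-(propan-2-yl)-1,2,3,3a,4,5,8,8a-octahydroazulen-4-yl] 4-hydroxybenzoate
Conditions: HF·pyridine, THF/pyridine, 0 °C to rt
Reagents that add atoms: none
Why: Fluoride cleavage of the aryl silyl ether should free the phenol without touching the ester, the enal or the tertiary alcohol.

**Compound list**
1 | prop-2-yn-1-ol | C#CCO | starting material
2 | isopropylmagnesium chloride | CC(C)[Mg]Cl | starting material
3 | 3-methyl-2-methylidenebutan-1-ol | CC(C)C(=C)CO | intermediate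
4 | [(2R)-2-(propan-2-yl)oxiran-2-yl]methanol | CC(C)[C@@]1(CO)CO1 | intermediate
5 | (2-methylprop-2-en-1-yl)magnesium chloride | CC(=C)C[Mg]Cl | starting material
6 | (2R)-5-methyl-2-(propan-2-yl)hex-5-ene-1,2-diol | CC(C)[C@@](O)(CO)CCC(C)=C | intermediate
7 | (2R)-2-hydroxy-5-methyl-2-(propan-2-yl)hex-5-enal | CC(C)[C@@](O)(C=O)CCC(C)=C | intermediate
8 | furan | c1ccoc1 | starting material
9 | 2-furyllithium | [Li]c1ccco1 | intermediate
10 | (2R)-1-(furan-2-yl)-5-methyl-2-(propan-2-yl)hex-5-ene-1,2-diol, both C1 epimers | CC(C)[C@@](O)(C(O)c1ccco1)CCC(C)=C | intermediate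
11 | 2,5-endoperoxide of the furan ring of 10 | CC(C)[C@@](O)(C(O)C12OOC(C=C1)O2)CCC(C)=C | intermediate
12 | 6-hydroxy-2-[(3R)-3-hydroxy-2,6-dimethylhept-6-en-3-yl]-2H-pyran-3(6H)-one, epimers at C2 and C6 | CC(C)[C@@](O)(C1OC(O)C=CC1=O)CCC(C)=C | intermediate
13 | 6-acetoxy-2-[(3R)-3-hydroxy-2,6-dimethylhept-6-en-3-yl]-2H-pyran-3(6H)-one | CC(C)[C@@](O)(C1OC(OC(C)=O)C=CC1=O)CCC(C)=C | intermediate
14 | 6-acetoxy-2-[(3R)-2,6-dimethyl-3-(trimethylsilyloxy)hept-6-en-3-yl]-2H-pyran-3(6H)-one | CC(C)[C@@](O[Si](C)(C)C)(C1OC(OC(C)=O)C=CC1=O)CCC(C)=C | intermediate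
15 | 2-[(3R)-2,6-dimethyl-3-(trimethylsilyloxy)hept-6-en-3-yl]pyrylium-3-olate | CC(C)[C@@](O[Si](C)(C)C)(c1[o+]cccc1[O-])CCC(C)=C | intermediate
16 | O3-trimethylsilyl ether of 17 | CC(C)[C@]1(O[Si](C)(C)C)CC[C@]2(C)C[C@H]3C=CC(=O)[C@]21O3 | intermediate
17 | 3aα,7α-epoxy-3β-hydroxy-8aβ-methyl-3α-(propan-2-yl)-2,3,3a,7,8,8a-hexahydroazulen-4(1H)-one | CC(C)[C@]1(O)CC[C@]2(C)C[C@H]3C=CC(=O)[C@]21O3 | intermediate
18 | 1,3-dioxolane | C1COCO1 | starting material
19 | 6α-(1,3-dioxolan-2-yl)-3aα,7α-epoxy-3β-hydroxy-8aβ-methyl-3α-(propan-2-yl)octahydroazulen-4(1H)-one | CC(C)[C@]1(O)CC[C@]2(C)C[C@H]3[C@H](C4OCCO4)CC(=O)[C@]21O3 | intermediate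
20 | bis(diiodosamarium) C3a=C4 enolate and C7 alkoxide from 19 | CC(C)[C@]1(O)CC[C@]2(C)C[C@H](O[Sm](I)I)[C@H](C3OCCO3)CC(O[Sm](I)I)=C21 | intermediate
21 | 3aβ-H (cis-fused) epimer of 22 | CC(C)[C@]1(O)CC[C@]2(C)C[C@H](O)[C@H](C3OCCO3)CC(=O)[C@@H]21 | intermediate
22 | 6α-(1,3-dioxolan-2-yl)-3β,7α-dihydroxy-8aβ-methyl-3α-(propan-2-yl)-3aα-H-octahydroazulen-4(1H)-one | CC(C)[C@]1(O)CC[C@]2(C)C[C@H](O)[C@H](C3OCCO3)CC(=O)[C@H]21 | intermediate
23 | 7α-acetoxy-6α-(1,3-dioxolan-2-yl)-3β-hydroxy-8aβ-methyl-3α-(propan-2-yl)-3aα-H-octahydroazulen-4(1H)-one | CC(C)[C@]1(O)CC[C@]2(C)C[C@H](OC(C)=O)[C@H](C3OCCO3)CC(=O)[C@H]21 | intermediate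
24 | 7α-acetoxy-6α-(1,3-dioxolan-2-yl)-8aβ-methyl-3α-(propan-2-yl)-3aα-H-decahydroazulene-3β,4α-diol | CC(C)[C@]1(O)CC[C@]2(C)C[C@H](OC(C)=O)[C@H](C3OCCO3)C[C@H](O)[C@H]21 | intermediate
25 | 4-[(tert-butyldimethylsilyl)oxy]benzoic acid | CC(C)(C)[Si](C)(C)Oc1ccc(cc1)C(O)=O | starting material
26 | 4α-O-[4-(tert-butyldimethylsilyloxy)benzoyl] ester of 24 | CC(C)[C@]1(O)CC[C@]2(C)C[C@H](OC(C)=O)[C@H](C3OCCO3)C[C@H](OC(=O)c3ccc(O[Si](C)(C)C(C)(C)C)cc3)[C@H]21 | intermediate
27 | 7α-acetoxy-6α-formyl analogue of 26 (β-acetoxy aldehyde) | CC(C)[C@]1(O)CC[C@]2(C)C[C@H](OC(C)=O)[C@H](C=O)C[C@H](OC(=O)c3ccc(O[Si](C)(C)C(C)(C)C)cc3)[C@H]21 | intermediate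
28 | O-(tert-butyldimethylsilyl) ether of the target | CC(C)[C@]1(O)CC[C@]2(C)CC=C(C=O)C[C@H](OC(=O)c3ccc(O[Si](C)(C)C(C)(C)C)cc3)[C@H]21 | intermediate
29 | [(3R,3aS,4S,8aR)-6-formyl-3-hydroxy-8a-methyl-3-(propan-2-yl)-1,2,3,3a,4,5,8,8a-octahydroazulen-4-yl] 4-hydroxybenzoate | CC(C)[C@]1(O)CC[C@]2(C)CC=C(C=O)C[C@H](OC(=O)c3ccc(O)cc3)[C@H]21 | target

Total steps: 15. Longest linear sequence: 15 steps (1 → 29).

**Steps most likely to fail**

Step 10 (H-3a). What may go wrong: kinetic protonation of the samarium enolate from the β face, which is flanked only by OH and CH3 and may be favoured by chelation of samarium to O3, would give mainly the cis-fused epimer. The imidazole equilibration may then be slow at the hindered C3a–H, may not lie far enough on the trans side, or may be accompanied by retro-aldol opening of the cyclopentanol. Fallback (kinetic control through a protecting group instead of the thermodynamic funnel): set out from 16, that is, omit the citric acid stage of step 8 and isolate the silyl ether. Photochemical dioxolane addition as in step 9 gives the O3-trimethylsilyl ether of 19, F1. SmI2/MeOH at −78 °C cleaves the bridge through the bis(diiodosamarium) enolate alkoxide F2, in which no hydroxyl holds samarium on the β face and the OSiMe3 group screens that face, so the proton should arrive on the α face from methanol bound at the O7 samarium alkoxide, giving the O3-trimethylsilyl ether of 22, F3. Because a silyl ether cannot undergo retro-aldol cleavage, F3 can also be equilibrated with DBU if needed. Citric acid in MeOH removes the silyl group and the route is rejoined at 22.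

Step 8 (key cycloaddition). What may go wrong: insufficient π-facial discrimination (silyloxy and isopropyl competing for the in-plane position beside the oxido group) and slow addition to the unactivated alkene, so that ylide dimerisation, or loss of the silyl group followed by bicycloketalisation, wins. Fallback (catalyst control and a more reactive dipole instead of substrate control alone): set out from 14 and run the cycloaddition under primary-amine/hydrogen-bond-donor dual catalysis (a chiral primary aminothiourea, an achiral aryl thiourea and AcOH, toluene, 40 °C). Condensation of the amine with the pyranone ketone gives an aminopyrylium, a more electron-rich dipole that adds under milder conditions, and the catalyst enantiomer is chosen so that its facial preference matches that of C3. Hydrolysis of the enamine gives 16 and, after citric acid/MeOH, 17, where the route is rejoined.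

Step 12 (C4 carbinol). What may go wrong: slow ligand exchange of the hindered tertiary hydroxyl with the triacetoxyborohydride, so that no reduction occurs or undirected hydride attack from the open face (that of H-3a) gives the C4 epimer. Fallback (covalent silicon tether in place of the reversible boron tether): set out from 23. ClSiMe2H/imidazole gives the O3-dimethylsilyl ether of 23, F4. Catalytic fluoride (CsF, THF, 0 °C) triggers intramolecular hydrosilylation of the C4 ketone, the Si–H held on O3 being delivered to the same carbonyl face as in step 12, to give the cyclic dimethylsilylene derivative of 24, F5. HF·pyridine cleaves the silylene and the route is rejoined at 24.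

**Further compounds**
F1 | step 10 | O3-trimethylsilyl ether of 19 | CC(C)[C@]1(O[Si](C)(C)C)CC[C@]2(C)C[C@H]3[C@H](C4OCCO4)CC(=O)[C@]21O3
F2 | step 10 | bis(diiodosamarium) enolate alkoxide from F1 | CC(C)[C@]1(O[Si](C)(C)C)CC[C@]2(C)C[C@H](O[Sm](I)I)[C@H](C3OCCO3)CC(O[Sm](I)I)=C21
F3 | step 10 | O3-trimethylsilyl ether of 22 | CC(C)[C@]1(O[Si](C)(C)C)CC[C@]2(C)C[C@H](O)[C@H](C3OCCO3)CC(=O)[C@H]21
F0 | step 8 | none | none
F4 | step 12 | O3-dimethylsilyl ether of 23 | CC(C)[C@]1(O[SiH](C)C)CC[C@]2(C)C[C@H](OC(C)=O)[C@H](C3OCCO3)CC(=O)[C@H]21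
F5 | step 12 | cyclic O3,O4-dimethylsilylene derivative of 24 | CC(C)[C@]1(O5)CC[C@]2(C)C[C@H](OC(C)=O)[C@H](C3OCCO3)C[C@H](O[Si]5(C)C)[C@H]21
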